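**Retrosynthetic overview**

- Agecorynin E (17) is traced back to its O-benzyl ether 16. The only stereocentre, C2 (S), is set by enantioselective hydride addition to C2 of the flat flavone 14 (C2=C3 of ring C).
- Ring C of 14 is cut at O1–C8a, C4–C4a and O1–C2, giving 3,4,5-trimethoxybenzyne and an arylpropiolic acid.
- The feature that carries the plan: ring A has O1 (on C8a) and the acyl carbon C4 (on C4a) on neighbouring carbons, with the C5 methoxy group next to C4a and H at C8. An aryne across C4a–C8a takes up a carboxylic acid in exactly this ortho pattern, and the C5 methoxy group fixes the orientation.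
- The ortho-silylaryl triflate 5 comes from 3,4,5-trimethoxyphenol (bromination, then silylation/retro-Brook shift/triflation). The acid 11 comes from vanillin (benzylation, Corey–Fuchs, CO2 quench).
- Ring order: rings A and B are bought; ring C is the only ring formed (step 6).

Key step: step 6

Numbering remark: flavonoid numbering is used throughout (ring C: O1, C2, C3, C4; ring A: C4a, C5–C8, C8a; ring B primed).
Assumption: in step 7 the (S)-antipode of DTBM-SEGPHOS is taken to deliver hydride to the Re face of C2; if a first run shows the opposite sense, the (R)-ligand is used with nothing else changed.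

**Route**

Step 1
Reactants: 1 3,4,5-trimethoxyphenol
Product: 2 2-bromo-3,4,5-trimethoxyphenol
Conditions: NBS (1.0 equiv), CH2Cl2, −78 °C to 0 °C
Reagents that add atoms: N-bromosuccinimide, O=C1CCC(=O)N1Br
Why: Electrophilic aromatic bromination directed ortho by the hydroxyl group; the two ortho positions are equivalent and the para position is blocked, so one equivalent at low temperature should stop at the monobromide.

Step 2
Reactants: 2 2-bromo-3,4,5-trimethoxyphenol
Product: 5 3,4,5-trimethoxy-2-(trimethylsilyl)phenyl trifluoromethanesulfonate, via aryl trimethylsilyl ether 3 (not isolated), via lithium 2-silylphenoxide 4 (not isolated)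
Conditions: HMDS, THF, reflux, then evaporate; n-BuLi (1.1 equiv), THF, −100 °C to −80 °C; Tf2O (1.2 equiv), −100 °C to rt
Reagents that add atoms: hexamethyldisilazane, C[Si](C)(C)N[Si](C)(C)C; trifluoromethanesulfonic anhydride, O=S(=O)(OS(=O)(=O)C(F)(F)F)C(F)(F)F
Why: Standard telescoped sequence to ortho-silylaryl triflates: O-silylation, bromine–lithium exchange, retro-Brook 1,3-shift of SiMe3 from oxygen to the lithiated carbon, and O-triflation of the resulting phenoxide, which places SiMe3 between the triflate and the neighbouring methoxy group.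

Step 3
Reactants: 6 vanillin; 7 benzyl bromide
Product: 8 4-(benzyloxy)-3-methoxybenzaldehyde
Conditions: K2CO3, DMF, rt
Reagents that add atoms: none
Why: Williamson etherification of the phenoxide, which leaves the aldehyde untouched (8 is also a catalogue compound, so this step can be skipped).

Step 4
Reactants: 8 4-(benzyloxy)-3-methoxybenzaldehyde
Product: 9 1-(benzyloxy)-4-(2,2-dibromoethenyl)-2-methoxybenzene
Conditions: CBr4, PPh3, CH2Cl2, 0 °C
Reagents that add atoms: carbon tetrabromide, BrC(Br)(Br)Br
Why: First stage of the Corey–Fuchs homologation, a Wittig-type olefination by the dibromomethylene ylide that tolerates aryl ethers.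

Step 5
Reactants: 9 1-(benzyloxy)-4-(2,2-dibromoethenyl)-2-methoxybenzene
Product: 11 3-[4-(benzyloxy)-3-methoxyphenyl]prop-2-ynoic acid, via lithium arylacetylide 10 (not isolated)
Conditions: n-BuLi (2.2 equiv), THF, −78 °C to 0 °C; CO2, −78 °C to rt; then 1 M HCl
Reagents that add atoms: carbon dioxide, O=C=O
Why: Second stage of the Corey–Fuchs sequence: two equivalents of n-BuLi convert the dibromoalkene into the lithium acetylide, which is carboxylated by CO2, and the benzyl ether is inert at these temperatures.

Step 6
Reactants: 5 3,4,5-trimethoxy-2-(trimethylsilyl)phenyl trifluoromethanesulfonate (1.5 equiv); 11 3-[4-(benzyloxy)-3-methoxyphenyl]prop-2-ynoic acid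
Product: 14 2-[4-(benzyloxy)-3-methoxyphenyl]-5,6,7-trimethoxy-4H-chromen-4-one, via 3,4,5-trimethoxybenzyne 12 (not isolated), via ortho-hydroxyaryl ynone 13 (not isolated)
Conditions: CsF (4 equiv), THF, 125 °C, sealed tube
Reagents that add atoms: none
Why: Fluoride removes SiMe3 from 5 and triflate leaves, giving aryne 12; the caesium carboxylate of 11 adds through oxygen to the aryne carbon that becomes C8a, and the aryl anion at C4a attacks the carbonyl of the new aryl ester through a four-membered alkoxide that opens to the ortho-acyl phenoxide of 13 (net insertion of the aryne into the C–O bond of the acid, an anionic Fries-type acyl shift). The closest known reaction type is the fluoride-induced insertion of arynes into carboxylic acids to give ortho-hydroxyaryl ketones, which with arylpropiolic acids continues to flavones. Ring C is closed by 6-endo-dig oxa-Michael addition of the phenoxide oxygen (O1) to the β-carbon of the ynone (C2), and the vinyl anion is protonated at C3 by the HF/bifluoride pool; no stereocentre is formed. The regiochemistry needed (oxygen at C8a, acyl at C4a) is secured by the methoxy group flanking one aryne terminus: its inductive pull and the aryne distortion it causes make the remote terminus the electrophilic one and place the developing carbanion ortho to OMe, at C4a. The 6-endo closure should win over 5-exo closure to the aurone because C2 is the conjugate position of the ynone and the flavone is the more stable product under hot, proton-shuttling conditions.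

Step 7
Reactants: 14 2-[4-(benzyloxy)-3-methoxyphenyl]-5,6,7-trimethoxy-4H-chromen-4-one
Product: 16 (2S)-2-[4-(benzyloxy)-3-methoxyphenyl]-5,6,7-trimethoxy-2,3-dihydro-4H-chromen-4-one, via silyl enol ether 15 (not isolated)
Conditions: Cu(OAc)2 (5 mol %), (S)-DTBM-SEGPHOS (5.5 mol %), (EtO)2MeSiH (3 equiv), toluene, 0 °C to rt; then 1 M HCl, THF, 0 °C
Reagents that add atoms: none
Why: Proposed new method: a ligated copper hydride formed from Cu(OAc)2 and the silane should add hydride to the β-carbon C2 of the vinylogous ester to give an O-bound copper enolate, which σ-bond metathesis with Si–H converts into silyl enol ether 15 while regenerating the hydride; the chiral bisphosphine selects the Re face of C2, which gives 2S, and holding the product as the silyl enol ether blocks 1,2-reduction and retro-oxa-Michael scrambling until the cold acidic work-up. The closest known reaction type is the copper hydride/chiral bisphosphine asymmetric 1,4-reduction of 2-alkylchromones and of β-aryl-β-alkyl enones; the extension is to a 2-aryl chromone with an electron-rich ring A.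

Step 8
Reactants: 16 (2S)-2-[4-(benzyloxy)-3-methoxyphenyl]-5,6,7-trimethoxy-2,3-dihydro-4H-chromen-4-one
Product: 17 agecorynin E
Conditions: H2 (1 atm), 10% Pd/C, EtOAc, rt, stopped at full conversion
Reagents that add atoms: none
Why: Hydrogenolysis of the aryl benzyl ether over Pd/C under neutral, base-free conditions, which should be faster than cleavage of the cyclic C2–O1 bond or ketone reduction and does not open the base-labile flavanone ring, so C2 stays 2S.

**Compound list**

1 | 3,4,5-trimethoxyphenol | COc1cc(O)cc(OC)c1OC | starting material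
2 | 2-bromo-3,4,5-trimethoxyphenol | COc1cc(O)c(Br)c(OC)c1OC | intermediate
3 | (2-bromo-3,4,5-trimethoxyphenoxy)trimethylsilane | COc1cc(O[Si](C)(C)C)c(Br)c(OC)c1OC | intermediate
4 | lithium 3,4,5-trimethoxy-2-(trimethylsilyl)phenoxide | [Li+].[O-]c1cc(OC)c(OC)c(OC)c1[Si](C)(C)C | intermediate
5 | 3,4,5-trimethoxy-2-(trimethylsilyl)phenyl trifluoromethanesulfonate | COc1cc(OS(=O)(=O)C(F)(F)F)c([Si](C)(C)C)c(OC)c1OC | intermediate
6 | vanillin | COc1cc(C=O)ccc1O | starting material
7 | benzyl bromide | BrCc1ccccc1 | starting material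
8 | 4-(benzyloxy)-3-methoxybenzaldehyde | COc1cc(C=O)ccc1OCc1ccccc1 | intermediate
9 | 1-(benzyloxy)-4-(2,2-dibromoethenyl)-2-methoxybenzene | COc1cc(C=C(Br)Br)ccc1OCc1ccccc1 | intermediate
10 | lithium [4-(benzyloxy)-3-methoxyphenyl]ethynide | [Li+].[C-]#Cc1ccc(OCc2ccccc2)c(OC)c1 | intermediate
11 | 3-[4-(benzyloxy)-3-methoxyphenyl]prop-2-ynoic acid | COc1cc(C#CC(=O)O)ccc1OCc1ccccc1 | intermediate
12 | 3,4,5-trimethoxybenzyne (1,2-didehydro-3,4,5-trimethoxybenzene) | COC1=CC#CC(OC)=C1OC | intermediate
13 | 3-[4-(benzyloxy)-3-methoxyphenyl]-1-(2-hydroxy-4,5,6-trimethoxyphenyl)prop-2-yn-1-one (present as its caesium phenoxide) | COc1cc(C#CC(=O)c2c(O)cc(OC)c(OC)c2OC)ccc1OCc1ccccc1 | intermediate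
14 | 2-[4-(benzyloxy)-3-methoxyphenyl]-5,6,7-trimethoxy-4H-chromen-4-one | COc1cc(-c2cc(=O)c3c(cc(OC)c(OC)c3OC)o2)ccc1OCc1ccccc1 | intermediate
15 | (2S)-2-[4-(benzyloxy)-3-methoxyphenyl]-4-{[diethoxy(methyl)silyl]oxy}-5,6,7-trimethoxy-2H-chromene | COc1cc([C@@H]2C=C(O[Si](C)(OCC)OCC)c3c(cc(OC)c(OC)c3OC)O2)ccc1OCc1ccccc1 | intermediate
16 | (2S)-2-[4-(benzyloxy)-3-methoxyphenyl]-5,6,7-trimethoxy-2,3-dihydro-4H-chromen-4-one | COc1cc([C@@H]2CC(=O)c3c(cc(OC)c(OC)c3OC)O2)ccc1OCc1ccccc1 | intermediate
17 | agecorynin E = (2S)-2-(4-hydroxy-3-methoxyphenyl)-5,6,7-trimethoxy-2,3-dihydro-4H-chromen-4-one | COc1cc([C@@H]2CC(=O)c3c(cc(OC)c(OC)c3OC)O2)ccc1O | target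

**Step count**

Total steps: 8.
Longest linear sequence: 6 steps (vanillin to 17 through steps 3, 4, 5, 6, 7 and 8); the aryne branch adds 2 steps (1 and 2) before the convergence in step 6.

**Steps most likely to fail**

1. Step 7 (proposed new method). Hydride transfer to the aryl-bearing, electron-rich β-carbon may be slow or poorly face-selective, and the copper enolate may expel the ring phenoxide before it is silylated, which would scramble C2. The fallback, by known chemistry, sets out from 14: asymmetric hydrogenation with the chiral ruthenium N-heterocyclic carbene catalyst made from [Ru(cod)(2-methylallyl)2], the imidazolinium salt SINpEt·HBF4 and KOtBu (H2 under pressure, hexane/toluene), with the carbene antipode that gives 2S. This reduces C2=C3 and also, in part or fully, the ketone, to give (2S,4S)-2-[4-(benzyloxy)-3-methoxyphenyl]-5,6,7-trimethoxychroman-4-ol F1 together with 16. The crude mixture is oxidised with Dess–Martin periodinane (NaHCO3, CH2Cl2), which removes the C4 stereocentre, and the route is rejoined at 16.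

2. Step 6 (key step). The aryl anion may be protonated before the acyl shift, so that O-arylation stops at the aryl ester; the caesium propiolate may lose CO2 at 125 °C; and part of the phenoxide may close 5-exo instead of 6-endo. The fallback sets out from 1 and 8 and builds ring C by the chalcone route. Ortho C-acetylation of 1 (AcOH, BF3·OEt2, 90 °C) gives 1-(2-hydroxy-4,5,6-trimethoxyphenyl)ethan-1-one F2. Claisen–Schmidt condensation with 8 (KOH, EtOH, rt) gives (E)-3-[4-(benzyloxy)-3-methoxyphenyl]-1-(2-hydroxy-4,5,6-trimethoxyphenyl)prop-2-en-1-one F3. Oxidative cyclisation (catalytic I2, DMSO, 130 °C) rejoins the route at 14.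

3. Step 8. Hydrogenolysis may also cleave the benzylic C2–O1 bond of ring C, or the freed 4'-hydroxyl may promote reversible ring-opening and erode the configuration at C2. The fallback sets out from 14 and moves the debenzylation ahead of the stereocentre. Hydrogenolysis at the flavone stage (H2, Pd/C, THF/MeOH) gives 2-(4-hydroxy-3-methoxyphenyl)-5,6,7-trimethoxy-4H-chromen-4-one F4. Silylation (TBSCl, imidazole, DMF) gives 2-{4-[(tert-butyldimethylsilyl)oxy]-3-methoxyphenyl}-5,6,7-trimethoxy-4H-chromen-4-one F5. Reduction as in step 7 passes through (2S)-2-{4-[(tert-butyldimethylsilyl)oxy]-3-methoxyphenyl}-4-{[diethoxy(methyl)silyl]oxy}-5,6,7-trimethoxy-2H-chromene F6 to (2S)-2-{4-[(tert-butyldimethylsilyl)oxy]-3-methoxyphenyl}-5,6,7-trimethoxy-2,3-dihydro-4H-chromen-4-one F7. Non-basic desilylation (HF·pyridine, pyridine, THF, 0 °C) rejoins the route at 17.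

**Further compounds**

F1 | step 7 | (2S,4S)-2-[4-(benzyloxy)-3-methoxyphenyl]-5,6,7-trimethoxychroman-4-ol | COc1cc([C@@H]2C[C@H](O)c3c(cc(OC)c(OC)c3OC)O2)ccc1OCc1ccccc1
F2 | step 6 | 1-(2-hydroxy-4,5,6-trimethoxyphenyl)ethan-1-one | CC(=O)c1c(O)cc(OC)c(OC)c1OC
F3 | step 6 | (E)-3-[4-(benzyloxy)-3-methoxyphenyl]-1-(2-hydroxy-4,5,6-trimethoxyphenyl)prop-2-en-1-one | COc1cc(/C=C/C(=O)c2c(O)cc(OC)c(OC)c2OC)ccc1OCc1ccccc1
F4 | step 8 | 2-(4-hydroxy-3-methoxyphenyl)-5,6,7-trimethoxy-4H-chromen-4-one | COc1cc(-c2cc(=O)c3c(cc(OC)c(OC)c3OC)o2)ccc1O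
F5 | step 8 | 2-{4-[(tert-butyldimethylsilyl)oxy]-3-methoxyphenyl}-5,6,7-trimethoxy-4H-chromen-4-one | COc1cc(-c2cc(=O)c3c(cc(OC)c(OC)c3OC)o2)ccc1O[Si](C)(C)C(C)(C)C
F6 | step 8 | (2S)-2-{4-[(tert-butyldimethylsilyl)oxy]-3-methoxyphenyl}-4-{[diethoxy(methyl)silyl]oxy}-5,6,7-trimethoxy-2H-chromene | COc1cc([C@@H]2C=C(O[Si](C)(OCC)OCC)c3c(cc(OC)c(OC)c3OC)O2)ccc1O[Si](C)(C)C(C)(C)C
F7 | step 8 | (2S)-2-{4-[(tert-butyldimethylsilyl)oxy]-3-methoxyphenyl}-5,6,7-trimethoxy-2,3-dihydro-4H-chromen-4-one | COc1cc([C@@H]2CC(=O)c3c(cc(OC)c(OC)c3OC)O2)ccc1O[Si](C)(C)C(C)(C)C
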